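**Plan**
Atom labels follow the chromanone numbering of the target (O1, C2, C3, C4, C4a, C5 to C8, C8a); ring A is the benzene ring, ring B the pyranone ring, ring C the pyrone.
Retrosynthesis: the C2–O1 hemiketal bond is opened first, then C3–C4 is cut (salicylate acetonide plus the dianion of a pyronyl acetone), then C4a–C5 of ring A, then C5–C6 and C7–C8 of a dioxinone-capped chain; in the pyrone arm the acetyl carbon is cut from the pyrone methyl carbon.
Enabling feature: ring A (C4a, C5, C6, C7, C8, C8a) bears oxygen at C7 and C8a, the acid-level carbon C4 on C4a and the 3-methylbutyl group on C5, the resorcylate pattern left when a β-polyketo chain begun by 4-methylpentanoate folds by aldol addition.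
Forward: the chain is built by two acylations of the trimethyldioxinone, ring A closes first by aldol cyclisation and aromatisation, O7 is benzylated, C3–C4 is made by opening the lactone with the pyronyl acetone dianion (ring C arrives preformed), ring B then closes by itself as the hemiketal, and hydrogenolysis gives the racemate.
Stereochemistry: C2 is the only stereocentre and is an epimerisable hemiketal carbon; it is set last by crystallisation-induced diastereomer transformation of the quinidinium or quininium pyronate and kept by cold liberation of the free acid.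

Key step: step 4

Assumption: C2 is configurationally labile in solution through ring–chain tautomerism, so the (2R) compound is delivered as a cold-handled solid; which cinchona base deposits the (2R) salt cannot be foreseen.

**Step 1**
Reactants: 1 2,2,6-trimethyl-4H-1,3-dioxin-4-one
Product: 3 2,2-dimethyl-6-(2-oxopropyl)-4H-1,3-dioxin-4-one, via lithium dienolate 2 (not isolated)
Conditions: 1 (2.0 equiv), LiN(SiMe3)2 (2.0 equiv), THF, −78 °C; AcCl (1.0 equiv), −78 °C; 1 M HCl quench
Reagents that add atoms: acetyl chloride, CC(=O)Cl
Why: γ-Deprotonation of the vinylogous ester gives dienolate 2, which is C-acylated at its terminal carbon by the acid chloride (vinylogous Claisen acylation), the second equivalent of 2 deprotonating the more acidic β-keto product so that it is not acylated again.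

**Step 2**
Reactants: 4 4-methylpentanoyl chloride
Product: 5 N-methoxy-N,4-dimethylpentanamide
Conditions: MeNH(OMe)·HCl (1.1 equiv), K2CO3 (2.5 equiv), CH2Cl2/H2O, 0 °C to rt
Reagents that add atoms: N,O-dimethylhydroxylamine hydrochloride, CNOC.Cl
Why: Schotten–Baumann N-acylation of the hydroxylamine by the acid chloride in a two-phase carbonate system is fast and has no competing site.

**Step 3**
Reactants: 3 2,2-dimethyl-6-(2-oxopropyl)-4H-1,3-dioxin-4-one; 5 N-methoxy-N,4-dimethylpentanamide
Product: 7 2,2-dimethyl-6-(7-methyl-2,4-dioxooctyl)-4H-1,3-dioxin-4-one, via dilithium dianion 6 (not isolated)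
Conditions: LiN(iPr)2 (2.1 equiv), THF, −78 °C; then 5, −78 to −40 °C; cold 1 M HCl to pH 3; crude product used at once
Reagents that add atoms: none
Why: The second deprotonation of 3 gives 1,3-dianion 6, whose terminal carbon is the most nucleophilic site and adds to the Weinreb amide (Weinreb ketone synthesis on a dicarbonyl dianion), the chelated tetrahedral adduct lasting until the cold acidic quench so that double addition and premature cyclisation of the diketone are avoided.

**Step 4**
Reactants: 7 2,2-dimethyl-6-(7-methyl-2,4-dioxooctyl)-4H-1,3-dioxin-4-one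
Product: 9 7-hydroxy-2,2-dimethyl-5-(3-methylbutyl)-4H-1,3-benzodioxin-4-one, via aldol adduct 8 (not isolated)
Conditions: Et3N (0.5 equiv), CH2Cl2, 0 °C to rt; then 1 M aq. HCl, rt
Reagents that add atoms: none
Why: Et3N removes a proton from C8, the methylene between the dioxinone and the first ketone, and the resulting extended dienolate attacks the C5 ketone through dioxinone carbon C4a, forming the C4a–C5 bond and giving tertiary aldol 8. The closure is a 6-(enolexo)-exo-trig aldol addition that creates ring A, and acid then drives E1cB-type loss of water across C5–C6 and enolisation of the C7 ketone, so that ring A becomes aromatic. The closest known reaction type is the amine-induced aromatisation of 6-(2,4-dioxoalkyl)-1,3-dioxin-4-ones to resorcylate acetonides, the laboratory counterpart of a polyketide aldol cyclisation. No stereocentre remains in 9, because the carbinol carbon of 8 ends as an sp2 carbon. The selectivity needed is regiochemical: the acetonide holds C4 as a cyclic acylal ester that no chain carbanion can acylate and ties O1 to it, so the Claisen folding to an acylphloroglucinol is closed, and of the possible aldol pairings only C4a to C5 gives a six-membered ring that can aromatise. Working at or below room temperature keeps the dioxinone from cycloreversion to the acylketene, whose capture by a chain enol would give a 4-hydroxy-2-pyrone instead.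

**Step 5**
Reactants: 9 7-hydroxy-2,2-dimethyl-5-(3-methylbutyl)-4H-1,3-benzodioxin-4-one
Product: 10 7-(benzyloxy)-2,2-dimethyl-5-(3-methylbutyl)-4H-1,3-benzodioxin-4-one
Conditions: BnBr (1.2 equiv), K2CO3 (2 equiv), DMF, rt
Reagents that add atoms: benzyl bromide, BrCc1ccccc1
Why: Williamson etherification of the only acidic OH under carbonate conditions that leave the acetonide untouched; masking O7 prevents a phenoxide in step 8 from deactivating C4 towards the carbanion.

**Step 6**
Reactants: 11 4-hydroxy-6-methyl-2H-pyran-2-one
Product: 12 4-(benzyloxy)-6-methyl-2H-pyran-2-one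
Conditions: BnOH, PPh3, DIAD, THF, 0 °C to rt
Reagents that add atoms: benzyl alcohol, OCc1ccccc1
Why: Mitsunobu O-alkylation, in which the acidic 4-OH of the pyrone serves as the pronucleophile and is benzylated on oxygen, avoiding the C3-benzylation that accompanies base and benzyl halide.

**Step 7**
Reactants: 12 4-(benzyloxy)-6-methyl-2H-pyran-2-one
Product: 14 4-(benzyloxy)-6-(2-oxopropyl)-2H-pyran-2-one, via lithiated pyrone 13 (not isolated)
Conditions: LiN(SiMe3)2 (1.1 equiv), THF, −78 °C; MeC(O)N(OMe)Me (1.2 equiv), −78 to −30 °C; 1 M HCl quench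
Reagents that add atoms: N-methoxy-N-methylacetamide, CC(=O)N(C)OC
Why: The 6-methyl group is the vinylogous α-position of the pyrone lactone, so the hindered amide base gives dienolate 13, which is acylated at the exocyclic carbon by the Weinreb amide (Weinreb ketone synthesis), the stable tetrahedral adduct keeping the more acidic product from quenching unreacted 13.

**Step 8**
Reactants: 10 7-(benzyloxy)-2,2-dimethyl-5-(3-methylbutyl)-4H-1,3-benzodioxin-4-one; 14 4-(benzyloxy)-6-(2-oxopropyl)-2H-pyran-2-one
Product: 17 rac-7-(benzyloxy)-2-{[4-(benzyloxy)-2-oxo-2H-pyran-6-yl]methyl}-2-hydroxy-5-(3-methylbutyl)-2,3-dihydro-4H-chromen-4-one, via dilithium dianion 15 (not isolated), via open-chain diketone 16 (not isolated)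
Conditions: 14 (3.0 equiv), LiN(iPr)2 (6.0 equiv), THF, −78 °C; then 10 (1.0 equiv), −78 to −20 °C; AcOH at −78 °C, pH 5 buffer work-up, no heating
Reagents that add atoms: none
Why: Terminal Claisen-type acylation of the 1,3-dianion of a vinylogous β-keto ester by the lactone carbonyl C4 of the salicylate acetonide: collapse of the adduct expels the ketal alkoxide, which sheds acetone and frees the O1 phenoxide, and on buffered acidification the phenol of 16 adds to the C2 ketone (6-exo-trig hemiketalisation) to close ring B, C2 arising as a racemate because nothing biases this reversible closure.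

**Step 9**
Reactants: 17 rac-7-(benzyloxy)-2-{[4-(benzyloxy)-2-oxo-2H-pyran-6-yl]methyl}-2-hydroxy-5-(3-methylbutyl)-2,3-dihydro-4H-chromen-4-one
Product: 18 rac-2,7-dihydroxy-2-[(4-hydroxy-2-oxo-2H-pyran-6-yl)methyl]-5-(3-methylbutyl)-2,3-dihydro-4H-chromen-4-one
Conditions: H2 (1 atm), Pd/C (10 wt% palladium metal on carbon), EtOAc, 20 °C, stopped after uptake of 2 equiv of H2
Reagents that add atoms: none
Why: Heterogeneous catalytic hydrogenolysis should cleave the aryl benzyl ether and the vinylogous benzyl ester of the pyrone faster than hydrogen adds to the pyrone ring or the aryl ketone at 1 atm, and the neutral medium spares the hemiketal from dehydration to the chromone; C2 stays racemic.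

**Step 10**
Reactants: 18 rac-2,7-dihydroxy-2-[(4-hydroxy-2-oxo-2H-pyran-6-yl)methyl]-5-(3-methylbutyl)-2,3-dihydro-4H-chromen-4-one
Product: 19 quinidinium or quininium 6-{[(2R)-2,7-dihydroxy-5-(3-methylbutyl)-4-oxo-3,4-dihydro-2H-chromen-2-yl]methyl}-2-oxo-2H-pyran-4-olate
Conditions: quinidine or quinine (1.0 equiv, whichever base deposits the (2R) salt), MeCN, 45 °C, slow cooling to 5 °C, slurry aged with stirring, filtered cold
Reagents that add atoms: quinidine or quinine, COc1ccc2nccc(C(C3CC4CCN3CC4C=C)O)c2c1
Why: Proposed new method: the 4-hydroxy-2-pyrone, a vinylogous carboxylic acid, should protonate the quinuclidine nitrogen of the selected cinchona base to give two diastereomeric ion pairs that interconvert in solution because the C2 hemiketal opens reversibly to the achiral open-chain phenol diketone under general acid–base catalysis by the ammonium pyronate buffer, so that crystallisation of the less soluble (2R) salt should drain the whole mixture into one solid diastereomer, C2 being set under thermodynamic control by the packing of the salt lattice; the closest known reaction type is the crystallisation-induced diastereomer transformation of chiral-amine salts of epimerisable acids, together with the mutarotation-driven crystallisation of a single anomer of a lactol.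

**Step 11**
Reactants: 19 quinidinium or quininium 6-{[(2R)-2,7-dihydroxy-5-(3-methylbutyl)-4-oxo-3,4-dihydro-2H-chromen-2-yl]methyl}-2-oxo-2H-pyran-4-olate
Product: 20 (2R)-2,7-dihydroxy-2-[(4-hydroxy-2-oxo-2H-pyran-6-yl)methyl]-5-(3-methylbutyl)-2,3-dihydro-4H-chromen-4-one
Conditions: EtOAc / 0.5 M aq. HCl, 0 °C, short contact; cold brine; Na2SO4; evaporation below 5 °C; stored as a solid at −20 °C
Reagents that add atoms: none
Why: Brønsted salt cleavage by proton transfer: the strong acid protonates the pyronate and carries the alkaloid cation into water, and with the amine gone and the temperature at 0 °C the ring–chain exchange that epimerises C2 should be slow enough for the configuration fixed in the crystal to pass into solid 20.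

**Compound list**
1 | 2,2,6-trimethyl-4H-1,3-dioxin-4-one | CC1=CC(=O)OC(C)(C)O1 | starting material
2 | lithium dienolate of 1 | [Li+].C=C1C=C([O-])OC(C)(C)O1 | intermediate
3 | 2,2-dimethyl-6-(2-oxopropyl)-4H-1,3-dioxin-4-one | CC(=O)CC1=CC(=O)OC(C)(C)O1 | intermediate
4 | 4-methylpentanoyl chloride | CC(C)CCC(=O)Cl | starting material
5 | N-methoxy-N,4-dimethylpentanamide | CC(C)CCC(=O)N(C)OC | intermediate
6 | dilithium dianion of 3 | [Li+].[Li+].C=C([O-])C=C1C=C([O-])OC(C)(C)O1 | intermediate
7 | 2,2-dimethyl-6-(7-methyl-2,4-dioxooctyl)-4H-1,3-dioxin-4-one | CC(C)CCC(=O)CC(=O)CC1=CC(=O)OC(C)(C)O1 | intermediate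
8 | rac-5-hydroxy-2,2-dimethyl-5-(3-methylbutyl)-5,6-dihydro-4H-1,3-benzodioxine-4,7(8H)-dione | CC(C)CCC1(O)CC(=O)CC2=C1C(=O)OC(C)(C)O2 | intermediate
9 | 7-hydroxy-2,2-dimethyl-5-(3-methylbutyl)-4H-1,3-benzodioxin-4-one | CC(C)CCc1cc(O)cc2c1C(=O)OC(C)(C)O2 | intermediate
10 | 7-(benzyloxy)-2,2-dimethyl-5-(3-methylbutyl)-4H-1,3-benzodioxin-4-one | CC(C)CCc1cc(OCc2ccccc2)cc2c1C(=O)OC(C)(C)O2 | intermediate
11 | 4-hydroxy-6-methyl-2H-pyran-2-one | Cc1cc(O)cc(=O)o1 | starting material
12 | 4-(benzyloxy)-6-methyl-2H-pyran-2-one | Cc1cc(OCc2ccccc2)cc(=O)o1 | intermediate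
13 | lithium dienolate of 12 | [Li+].C=C1C=C(OCc2ccccc2)C=C([O-])O1 | intermediate
14 | 4-(benzyloxy)-6-(2-oxopropyl)-2H-pyran-2-one | CC(=O)Cc1cc(OCc2ccccc2)cc(=O)o1 | intermediate
15 | dilithium dianion of 14 | [Li+].[Li+].C=C([O-])C=C1C=C(OCc2ccccc2)C=C([O-])O1 | intermediate
16 | 1-[4-(benzyloxy)-2-hydroxy-6-(3-methylbutyl)phenyl]-4-[4-(benzyloxy)-2-oxo-2H-pyran-6-yl]butane-1,3-dione | CC(C)CCc1cc(OCc2ccccc2)cc(O)c1C(=O)CC(=O)Cc1cc(OCc2ccccc2)cc(=O)o1 | intermediate
17 | rac-7-(benzyloxy)-2-{[4-(benzyloxy)-2-oxo-2H-pyran-6-yl]methyl}-2-hydroxy-5-(3-methylbutyl)-2,3-dihydro-4H-chromen-4-one | CC(C)CCc1cc(OCc2ccccc2)cc2c1C(=O)CC(O)(Cc1cc(OCc3ccccc3)cc(=O)o1)O2 | intermediate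
18 | rac-2,7-dihydroxy-2-[(4-hydroxy-2-oxo-2H-pyran-6-yl)methyl]-5-(3-methylbutyl)-2,3-dihydro-4H-chromen-4-one | CC(C)CCc1cc(O)cc2c1C(=O)CC(O)(Cc1cc(O)cc(=O)o1)O2 | intermediate
19 | quinidinium or quininium 6-{[(2R)-2,7-dihydroxy-5-(3-methylbutyl)-4-oxo-3,4-dihydro-2H-chromen-2-yl]methyl}-2-oxo-2H-pyran-4-olate (alkaloid drawn without its configuration, here and in step 10) | CC(C)CCc1cc(O)cc2c1C(=O)C[C@@](O)(Cc1cc([O-])cc(=O)o1)O2.COc1ccc2nccc(C(C3CC4CC[NH+]3CC4C=C)O)c2c1 | intermediate
20 | (2R)-2,7-dihydroxy-2-[(4-hydroxy-2-oxo-2H-pyran-6-yl)methyl]-5-(3-methylbutyl)-2,3-dihydro-4H-chromen-4-one | CC(C)CCc1cc(O)cc2c1C(=O)C[C@@](O)(Cc1cc(O)cc(=O)o1)O2 | target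

**Count**
Total steps: 11. Longest linear sequence: 8 steps (steps 1, 3, 4, 5, 8, 9, 10, 11).

**Steps most likely to fail**

Step 10 (bears the label "Proposed new method:"). The salt may separate as an oil, or both diastereomers may enter one solid phase. Ring opening at C2 may be slower than crystal growth, so that no enrichment beyond the solubility difference is reached. The lattice may select the (2S) hemiketal with both cinchona bases, and prolonged warming with the amine may cause slow dehydration to the chromone. The fallback uses known chemistry: racemate 18 would be resolved by preparative chromatography on a polysaccharide chiral stationary phase, amylose tris(3,5-dimethylphenylcarbamate), with heptane/EtOH containing 0.1% HCO2H at a column temperature near −10 °C. The (2R) fractions would be evaporated cold, and the (2S) fractions re-equilibrated with a trace of Et3N and injected again. The fallback sets out from 18 and comes back at 20, so salt 19 and step 11 are not needed; it makes no new compound (F0).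

Step 8. Carbonyl C4 is flanked by the C5 alkyl group and the ketal oxygen and is conjugated with the O7 ether, so attack of the stabilised dianion may be slower than proton transfer or self-condensation of the dianion at the pyrone carbonyl. The acetone set free may also consume dianion. The fallback replaces the acylation of a hindered lactone by an aldol addition to an aldehyde followed by oxidation. It sets out from 10: iBu2AlH in CH2Cl2 at −78 °C would reduce the lactone to the lactol, which sheds acetone on work-up to give 4-(benzyloxy)-2-hydroxy-6-(3-methylbutyl)benzaldehyde F1. BnBr and K2CO3 in DMF would give 2,4-bis(benzyloxy)-6-(3-methylbutyl)benzaldehyde F2. Addition of dianion 15 (from 14 and 2 equiv of LiN(iPr)2, THF, −78 °C) would give the aldol rac-4-(benzyloxy)-6-{4-[2,4-bis(benzyloxy)-6-(3-methylbutyl)phenyl]-4-hydroxy-2-oxobutyl}-2H-pyran-2-one F3. Dess–Martin periodinane in buffered CH2Cl2 would oxidise it to 1-[2,4-bis(benzyloxy)-6-(3-methylbutyl)phenyl]-4-[4-(benzyloxy)-2-oxo-2H-pyran-6-yl]butane-1,3-dione F4. Hydrogenolysis of the three benzyl groups under the conditions of step 9 would free the O1 phenol, which closes the hemiketal, and the route is rejoined at 18.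

Step 9. Saturation of the C5–C6 double bond of the pyrone, or reduction of the aryl ketone, may set in before the slower of the two benzyl groups is gone. The fallback removes the benzyl groups without a reductant: 17 would be treated with BCl3 (4 equiv) and pentamethylbenzene (6 equiv) as benzyl cation scavenger in CH2Cl2 at −78 °C, and quenched cold with MeOH and pH 5 buffer. It sets out from 17 and comes back at 18; it makes no new compound (F0).

**Further compounds**
F0 | step 10 | none | none
F1 | step 8 | 4-(benzyloxy)-2-hydroxy-6-(3-methylbutyl)benzaldehyde | CC(C)CCc1cc(OCc2ccccc2)cc(O)c1C=O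
F2 | step 8 | 2,4-bis(benzyloxy)-6-(3-methylbutyl)benzaldehyde | CC(C)CCc1cc(OCc2ccccc2)cc(OCc2ccccc2)c1C=O
F3 | step 8 | rac-4-(benzyloxy)-6-{4-[2,4-bis(benzyloxy)-6-(3-methylbutyl)phenyl]-4-hydroxy-2-oxobutyl}-2H-pyran-2-one | CC(C)CCc1cc(OCc2ccccc2)cc(OCc2ccccc2)c1C(O)CC(=O)Cc1cc(OCc2ccccc2)cc(=O)o1
F4 | step 8 | 1-[2,4-bis(benzyloxy)-6-(3-methylbutyl)phenyl]-4-[4-(benzyloxy)-2-oxo-2H-pyran-6-yl]butane-1,3-dione | CC(C)CCc1cc(OCc2ccccc2)cc(OCc2ccccc2)c1C(=O)CC(=O)Cc1cc(OCc2ccccc2)cc(=O)o1
F0 | step 9 | none | none
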